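All runs were computed with constants of no real substance, and the scatter is random.

**A stalled run.** Substrate cannot be what stopped the teal run: 36% of it stands at 25.0 min, while product has hardly moved since 15.0 min. The green run, with 19 mol% of free catalyst against teal's 23 mol% and the same other charges, stalls lower, with late readings near 52.3% product against 62.7%.

the same everywhere: substrate 0.038 M; capture agent 0.0114 M

| flask | partner | free catalyst | remark | time |
|---|---|---|---|---|
| green | 2 equiv | 19 mol% | run made earlier |  |
| blue | 2 equiv | 20 mol% | run made earlier |  |
| teal | 2 equiv | 23 mol% | run made earlier |  |
| Saturday's | 2.00 equiv | 15 mol% |  | 25 min |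
| Tuesday's | 2.00 equiv | 30 mol% |  | 25 min |

| run | time / min | catalyst intermediate D / % | substrate / % | product / % |
|---|---|---|---|---|
| green | 5.00 | 2 | 65 | 39 |
| green | 10.0 | 0 | 50 | 49 |
| green | 15.0 | 0 | 45 | 52 |
| green | 20.0 | 3 | 48 | 53 |
| green | 25.0 | 0 | 46 | 52 |
| blue | 2.00 | 0 | 81 | 18 |
| blue | 6.00 | 3 | 56 | 45 |
| blue | 12.0 | 3 | 46 | 54 |
| blue | 20.0 | 1 | 43 | 56 |
| blue | 25.0 | 0 | 43 | 58 |
| teal | 5.00 | 2 | 57 | 42 |
| teal | 10.0 | 0 | 43 | 55 |
| teal | 15.0 | 0 | 37 | 61 |
| teal | 20.0 | 1 | 38 | 65 |
| teal | 25.0 | 0 | 36 | 62 |

(each reading ± 1.5 percentage points)

- reactions considered so far: catalyst intermediate D -> free catalyst + product; partner -> decomposed reagent; substrate + catalyst intermediate C <-> catalyst intermediate D; partner + free catalyst <-> catalyst intermediate A; catalyst intermediate A -> catalyst intermediate B; catalyst intermediate B -> released group + catalyst intermediate C; catalyst intermediate A + capture agent -> trapped intermediate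

1. which of these there is most of at the end, counted by the substrate in it, Saturday's (product / substrate / catalyst intermediate D)
2. which of these there is most of at the end, counted by the substrate in it, Tuesday's (product / substrate / catalyst intermediate D)
3. the largest of these amounts at the end, in percent of the substrate charged, Saturday's
4. the largest of these amounts at the end, in percent of the substrate charged, Tuesday's

**Two exits.** Catalyst intermediate D reads at most 3% in the green run, so this reckoning takes the fast steps of the round at steady state, with catalyst near its charge c(free catalyst). Partner then leaves by two doors: its own decay, and the catalyst route, pseudo-first-order in partner. Both scale with c(partner), so their ratio holds through a run. Each product costs one partner; with y the product as a fraction of substrate, y/(2 − y) is partner used per partner decayed.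

That split reads 0.354 for green, less than teal's 0.456: teal's extra catalyst wins more of the same partner. Divided by c(free catalyst) and averaged, the two give 50.6 /M, the split constant g, partner used per partner decayed per molar of catalyst.

**Own reckoning.** Saturday's has c(free catalyst) = 0.00570 M, so g·c = 0.289 and y = 44.8%, which leaves substrate ahead. Tuesday's has y = 73.2%, with product ahead.

**The forecast.** It holds that “partner decay probably also helps end the run”, and it names substrate at 60% for Saturday's and product at 77% for Tuesday's.

**The result.** Saturday's ends with substrate at 54.3%, 5.7 percentage points under the forecast, and Tuesday's with product at 74.3%.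

    catalyst intermediate D → free catalyst + product (k = 23.0 /min)
    partner → decomposed reagent (k = 0.190 /min)
    substrate + catalyst intermediate C ⇌ catalyst intermediate D (K = 33.0 /M, k = 220 /M/min)
    partner + free catalyst ⇌ catalyst intermediate A (K = 8.00 /M, k = 34.0 /M/min)
    catalyst intermediate A → catalyst intermediate B (k = 3.10 /min)
    catalyst intermediate B → released group + catalyst intermediate C (k = 25.0 /min)
    catalyst intermediate A + capture agent → trapped intermediate (k = 15.0 /M/min)

**Why it stops.** Saturday's flask holds 0.0174 M of released group against 0.0576 M of decomposed reagent, a split of 0.302, where g·c gave 0.289. Partner, charged at 2.00 equiv, is the first charge to run out there: it is down to 0.174% of its charge at 25.0 min, with 54% of the substrate left. Its decay is the main reason for the stop: without that step the same flask gives 99.7% product instead of 45.7%.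

**A dilute flask.** Tuesday's recipe at 0.0095 M of substrate has c(free catalyst) = 0.00285 M, so g gives y = 25.2%. The computed flask ends at 30.3% product, with substrate holding most.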